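**Retrosynthetic overview**
1. Open ring C of the flavanone at the O1–C2 bond (retro oxa-Michael). This gives the achiral (E)-2',4',4-trihydroxy-3',5'-diprenylchalcone. Closing this C–O bond forms the only new ring and sets the only stereocentre (C2, S).
2. Cut the chalcone Cα=Cβ bond (Claisen–Schmidt) to give 3,5-diprenyl-2,4-dihydroxyacetophenone and 4-hydroxybenzaldehyde.
3. Remove both prenyl groups (phenoxide C-alkylation) to give 2,4-dihydroxyacetophenone and two prenyl bromide.
4. Ring order: rings A and B are bought and ring C is made last. No protecting groups are used.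

Assumption: the [C@H] centre of the given SMILES is read as (2S). One analytical run confirms which catalyst antipode delivers (2S), and that one (from the corresponding tert-leucine) is used.

Catalyst of step 3 ("BIMP catalyst", made separately from tert-leucinol and not counted in the steps; the SMILES omits its configuration): 1-[3,5-bis(trifluoromethyl)phenyl]-3-[3,3-dimethyl-1-{[tris(4-methoxyphenyl)-λ5-phosphanylidene]amino}butan-2-yl]thiourea, COc1ccc(cc1)P(=NCC(NC(=S)Nc1cc(cc(c1)C(F)(F)F)C(F)(F)F)C(C)(C)C)(c1ccc(OC)cc1)c1ccc(OC)cc1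

**Route**

Step 1
Reactants: 1 2,4-dihydroxyacetophenone (resacetophenone); 2 prenyl bromide (1-bromo-3-methylbut-2-ene, 2.5 equiv)
Product: 5 1-[2,4-dihydroxy-3,5-bis(3-methylbut-2-enyl)phenyl]ethanone (3,5-diprenylresacetophenone), via 3-prenylresacetophenone 3 (not isolated), via 5-prenylresacetophenone 4 (not isolated)
Conditions: KOH (3.0 equiv), H2O, 0 °C → rt, 16 h; 1 M HCl to pH 4; chromatography
Reagents that add atoms: prenyl bromide (2), CC(C)=CCBr
Why: This is ambident-phenoxide C-alkylation (SN2 on the primary allylic bromide), steered to carbon because water hydrogen-bonds the phenoxide oxygen; C3 and C5 are the only ring positions ortho/para to both oxygens, so 3 and 4 both funnel into 5; the known reaction gives only about 25–35 % but runs on very cheap material, and no stereocentre is formed.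

Step 2
Reactants: 5 3,5-diprenylresacetophenone; 6 4-hydroxybenzaldehyde (1.5 equiv)
Product: 8 (E)-1-[2,4-dihydroxy-3,5-bis(3-methylbut-2-enyl)phenyl]-3-(4-hydroxyphenyl)prop-2-en-1-one, via racemic aldol adduct 7 (not isolated)
Conditions: KOH (50 % aq, 20 equiv), EtOH, N2, rt → 45 °C, 48 h; cold 2 M HCl to pH 4; crystallisation, dry thoroughly
Reagents that add atoms: 4-hydroxybenzaldehyde (6), O=Cc1ccc(O)cc1
Why: This is a Claisen–Schmidt condensation (crossed aldol, E1cB dehydration) in which 6 cannot enolise and 5 is the only enolate source; loss of water from 7 gives the conjugated (E)-enone under thermodynamic control, the large excess of KOH offsets deactivation by phenoxide formation, and the chalcone polyanion cannot ring-close, so 8 is isolated open and free of racemic flavanone; the carbinol centre of 7 is erased.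

Step 3
Reactants: 8 (E)-2',4',4-trihydroxy-3',5'-diprenylchalcone
Product: 10 (2S)-7-hydroxy-2-(4-hydroxyphenyl)-6,8-bis(3-methylbut-2-enyl)-2,3-dihydrochromen-4-one, via catalyst-bound enolate 9 (not isolated)
Conditions: BIMP catalyst (10 mol%, enantiomer chosen for the 2S configuration of 10), 4 Å MS, PhMe–THF 9:1 (0.1 M), N2, dark, 0 °C → rt, 48–72 h, stop at about 90 % conversion; silica plug, chromatography, one recrystallisation (PhMe–heptane)
Reagents that add atoms: none
Why: Proposed new method: enantioselective 6-endo-trig intramolecular oxa-Michael cyclisation of an unactivated, fully unprotected 2'-hydroxychalcone under bifunctional iminophosphorane catalysis; the strongly basic P=N site ionises the substrate to a tight aminophosphonium phenoxide ion pair, which rests as the 4'-phenoxide and relays a proton to give the reactive 2'-phenoxide; the two thiourea N–H bonds and the P–N–H+ form an oxyanion hole on the enone oxygen that replaces the internal 2'-OH···O=C hydrogen bond and stabilises the developing enolate 9; the tert-butyl wall of the chosen enantiomer leaves only the Si face of C-β open to the tethered phenoxide, and this C–O bond formation sets (2S); C-protonation of 9 by the next substrate phenol turns the catalyst over; only about 10 % of the material is ever ionised and the acidic 7-OH buffers the medium, which also keeps the ring B phenol un-ionised and shuts the quinone-methide opening, so retro-Michael racemisation should be slow against ring closure (flavanone favoured about 9:1 or better); the closest known reaction types are iminophosphorane-catalysed intramolecular oxa-Michael addition of alcohols to α,β-unsaturated esters and amides and cinchona-thiourea cyclisation of ester-activated 2'-hydroxychalcones, neither shown on a plain chalcone carrying free phenols.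

**Compound list**
1 | 2,4-dihydroxyacetophenone (resacetophenone) | CC(=O)c1ccc(O)cc1O | starting material
2 | prenyl bromide (1-bromo-3-methylbut-2-ene) | CC(C)=CCBr | starting material
3 | 1-[2,4-dihydroxy-3-(3-methylbut-2-enyl)phenyl]ethanone (3-prenylresacetophenone, not isolated) | CC(=O)c1ccc(O)c(CC=C(C)C)c1O | intermediate
4 | 1-[2,4-dihydroxy-5-(3-methylbut-2-enyl)phenyl]ethanone (5-prenylresacetophenone, not isolated) | CC(=O)c1cc(CC=C(C)C)c(O)cc1O | intermediate
5 | 1-[2,4-dihydroxy-3,5-bis(3-methylbut-2-enyl)phenyl]ethanone | CC(=O)c1cc(CC=C(C)C)c(O)c(CC=C(C)C)c1O | intermediate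
6 | 4-hydroxybenzaldehyde | O=Cc1ccc(O)cc1 | starting material
7 | 1-[2,4-dihydroxy-3,5-bis(3-methylbut-2-enyl)phenyl]-3-hydroxy-3-(4-hydroxyphenyl)propan-1-one (racemic aldol adduct, not isolated) | CC(C)=CCc1cc(C(=O)CC(O)c2ccc(O)cc2)c(O)c(CC=C(C)C)c1O | intermediate
8 | (E)-1-[2,4-dihydroxy-3,5-bis(3-methylbut-2-enyl)phenyl]-3-(4-hydroxyphenyl)prop-2-en-1-one | CC(C)=CCc1cc(C(=O)/C=C/c2ccc(O)cc2)c(O)c(CC=C(C)C)c1O | intermediate
9 | (2S)-2-(4-hydroxyphenyl)-6,8-bis(3-methylbut-2-enyl)-2H-chromene-4,7-diol (catalyst-bound enolate drawn as its neutral enol, not isolated) | CC(C)=CCc1cc2c(c(CC=C(C)C)c1O)O[C@H](c1ccc(O)cc1)C=C2O | intermediate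
10 | (2S)-7-hydroxy-2-(4-hydroxyphenyl)-6,8-bis(3-methylbut-2-enyl)-2,3-dihydrochromen-4-one | CC(C)=CCc1cc2c(c(CC=C(C)C)c1O)O[C@H](c1ccc(O)cc1)CC2=O | target

**Total step count:** 3. **Longest linear sequence:** 3 (1 → 5 → 8 → 10).

**Steps most likely to fail**

Step 3 (the proposed new step).
- Risks: the base may sit unproductively on the 4'- and 4-phenoxides and turn over slowly. Facial control on an unactivated chalcone may be modest. The ee can erode through reversible ring opening.
- Fallback (known chemistry): it sets out from 8. NaOAc in refluxing EtOH closes the ring without stereocontrol to give racemic 7-hydroxy-2-(4-hydroxyphenyl)-6,8-diprenylchroman-4-one F1. Preparative chiral HPLC or SFC on an amylose tris(3,5-dimethylphenylcarbamate) phase separates F1 into 10 and the (2R)-enantiomer F2. F2 is re-racemised to F1 under the same NaOAc conditions and recycled. The fallback comes back to the route at 10.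

Step 1.
- Risks: O-alkylation, incomplete alkylation, geminal dialkylation at C3 and hydrolysis of 2 all compete, and the separation is tedious.
- Fallback: it sets out from 1. Allyl bromide, K2CO3, DMF, 60 °C gives 1-[2,4-bis(prop-2-enyloxy)phenyl]ethanone F3. A double aromatic Claisen rearrangement (N,N-diethylaniline, 200 °C) follows. Only C3 and C5 can accept the allyl groups, by an ortho shift or by an ortho shift followed by a Cope shift to the para position. This gives 1-[2,4-dihydroxy-3,5-bis(prop-2-enyl)phenyl]ethanone F4. Double cross-metathesis with excess 2-methylbut-2-ene (second-generation Grubbs catalyst RuCl2(=CHPh)(PCy3)(SIMes), CH2Cl2, 40 °C) converts both allyl groups into prenyl groups. The fallback comes back to the route at 5.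

Step 2.
- Risks: both partners are deactivated as phenoxides, so conversion may stall or the mass balance may be poor.
- Fallback: it sets out from 5 and 6. MOMCl, K2CO3, acetone on 5 leaves the chelated 2-OH free and gives 1-[2-hydroxy-4-(methoxymethoxy)-3,5-bis(3-methylbut-2-enyl)phenyl]ethanone F5. MOMCl, iPr2NEt, CH2Cl2 on 6 gives 4-(methoxymethoxy)benzaldehyde F6. Condensation of these two (KOH, EtOH, rt) is now fast and gives (E)-1-[2-hydroxy-4-(methoxymethoxy)-3,5-bis(3-methylbut-2-enyl)phenyl]-3-[4-(methoxymethoxy)phenyl]prop-2-en-1-one F7. Brief treatment with 3 M HCl in MeOH at 50 °C removes both acetals. The fallback comes back to the route at 8.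

**Further compounds**
F1 | step 3 | racemic 7-hydroxy-2-(4-hydroxyphenyl)-6,8-bis(3-methylbut-2-enyl)-2,3-dihydrochromen-4-one | CC(C)=CCc1cc2c(c(CC=C(C)C)c1O)OC(c1ccc(O)cc1)CC2=O
F2 | step 3 | (2R)-7-hydroxy-2-(4-hydroxyphenyl)-6,8-bis(3-methylbut-2-enyl)-2,3-dihydrochromen-4-one | CC(C)=CCc1cc2c(c(CC=C(C)C)c1O)O[C@@H](c1ccc(O)cc1)CC2=O
F3 | step 1 | 1-[2,4-bis(prop-2-enyloxy)phenyl]ethanone | CC(=O)c1ccc(OCC=C)cc1OCC=C
F4 | step 1 | 1-[2,4-dihydroxy-3,5-bis(prop-2-enyl)phenyl]ethanone | CC(=O)c1cc(CC=C)c(O)c(CC=C)c1O
F5 | step 2 | 1-[2-hydroxy-4-(methoxymethoxy)-3,5-bis(3-methylbut-2-enyl)phenyl]ethanone | CC(=O)c1cc(CC=C(C)C)c(OCOC)c(CC=C(C)C)c1O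
F6 | step 2 | 4-(methoxymethoxy)benzaldehyde | COCOc1ccc(C=O)cc1
F7 | step 2 | (E)-1-[2-hydroxy-4-(methoxymethoxy)-3,5-bis(3-methylbut-2-enyl)phenyl]-3-[4-(methoxymethoxy)phenyl]prop-2-en-1-one | COCOc1ccc(/C=C/C(=O)c2cc(CC=C(C)C)c(OCOC)c(CC=C(C)C)c2O)cc1
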